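**Retrosynthetic overview**
1. The C4–C6 interflavan bond is made last but one: a flavan-4-yl cation from the 2,3-trans unit (18) is attacked by C6 of the 2,3-cis unit (17); six benzyl ethers are removed at the end.
2. Both flavan-3-ol units come from one anti-diol (15) by closing ring C at O1–C2: SN1 closure gives (2R,3S)-trans, Mitsunobu inversion gives (2S,3S)-cis.
3. Diol 15 comes from the ring B aryllithium (from catechol) opening the (S)-3-hydroxydihydrocoumarin 9 (ring A plus C2–C4), then chelation-controlled reduction.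
4. Lactone 9 comes from asymmetric transfer hydrogenation of 3-hydroxycoumarin 8; 8 comes from the key one-carbon ring expansion (1,2-aryl shift) of benzofuran-2,3-dione 5, made from resorcinol monobenzyl ether and oxalyl chloride.
5. Ring order: ring A (resorcinol) → five-membered keto lactone → six-membered lactone by ring expansion (brings in C4 and the C3 oxygen) → opened by ring B → ring C closed in each unit → union.

Assumption: the SMILES is read as upper unit (2R,3S,4R), lower unit (2S,3S).

**Route**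

Step 1
Reactants: 1 resorcinol
Product: 2 3-(benzyloxy)phenol
Conditions: BnBr (0.5 equiv), K2CO3, acetone, reflux; excess 1 recovered
Reagents that add atoms: benzyl bromide BrCc1ccccc1
Why: Williamson mono-O-benzylation, kept statistical in favour of the monoether by excess resorcinol; no stereocenter.

Step 2
Reactants: 2 3-(benzyloxy)phenol; 3 oxalyl chloride
Product: 5 6-(benzyloxy)-1-benzofuran-2,3-dione, via aryl chlorooxoacetate 4 (not isolated)
Conditions: (COCl)2, CH2Cl2, 0 °C to rt; then TiCl4 (1.1 equiv), −20 to 0 °C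
Reagents that add atoms: none
Why: O-acylation followed by intramolecular Friedel–Crafts acylation (Stollé-type, as for isatins) at the ring position para to the benzyloxy group closes the five-membered α-keto lactone; no stereocenter.

Step 3
Reactants: 5 6-(benzyloxy)-1-benzofuran-2,3-dione; 6 (trimethylsilyl)diazomethane
Product: 8 7-(benzyloxy)-3-hydroxy-2H-chromen-2-one, via silyl enol ether 7 (not isolated)
Conditions: Me3SiCHN2 (1.3 equiv), BF3·OEt2 (0.3 equiv), CH2Cl2, −78 to −20 °C; then aq. citric acid, THF, rt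
Reagents that add atoms: none
Why: Eistert-type diazo ring expansion (the oxygen analogue of isatin → 3-hydroxyquinolin-2-one): the activated C3 ketone adds the diazo carbon, N2 leaves with a 1,2-shift of the electron-rich aryl carbon, and the α-silyl ketone collapses to enol silyl ether 7, which cannot homologate again and is hydrolysed; no stereocenter.

Step 4
Reactants: 8 7-(benzyloxy)-3-hydroxy-2H-chromen-2-one
Product: 9 (3S)-7-(benzyloxy)-3-hydroxy-3,4-dihydro-2H-chromen-2-one
Conditions: RuCl[(S,S)-TsDPEN](p-cymene) (1 mol%), HCO2H/Et3N (5:2), EtOAc, 30 °C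
Reagents that add atoms: none
Why: Proposed new method: the stable enol 8 is reduced through its minor α-keto lactone tautomer (chromane-2,3-dione), which HCO2H/Et3N keeps in fast exchange and which the bifunctional Ru–H/N–H catalyst reduces at the very electrophilic ketone with the lactone carbonyl in the aryl-like position, so catalyst control sets C3 as S (the mirror-image catalyst is used if the sense proves opposite); closest known reaction type is Noyori–Ikariya asymmetric transfer hydrogenation of α-keto esters and α-keto lactones.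

Step 5
Reactants: 10 catechol
Product: 11 1,2-bis(benzyloxy)benzene
Conditions: BnBr (2.2 equiv), K2CO3, DMF, 60 °C
Reagents that add atoms: benzyl bromide BrCc1ccccc1
Why: double Williamson etherification; no stereocenter.

Step 6
Reactants: 11 1,2-bis(benzyloxy)benzene
Product: 12 4-bromo-1,2-bis(benzyloxy)benzene
Conditions: NBS (1.05 equiv), MeCN, 0 °C to rt
Reagents that add atoms: N-bromosuccinimide O=C1CCC(=O)N1Br
Why: electrophilic aromatic bromination para to an alkoxy group, the only unhindered activated position; no stereocenter.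

Step 7
Reactants: 12 4-bromo-1,2-bis(benzyloxy)benzene; 9 (3S)-7-(benzyloxy)-3-hydroxy-3,4-dihydro-2H-chromen-2-one
Product: 15 (1R,2S)-1-[3,4-bis(benzyloxy)phenyl]-3-[4-(benzyloxy)-2-hydroxyphenyl]propane-1,2-diol, via aryllithium 13 (not isolated), via hydroxy ketone 14 (not isolated)
Conditions: 12, n-BuLi, THF, −78 °C; added to 9 pre-treated with LiN(SiMe3)2 (1.0 equiv), THF, −78 °C; then MeOH, NaBH4, −78 to 0 °C; H2O
Reagents that add atoms: none
Why: Br/Li exchange and acyl substitution at the aryl lactone (phenoxide leaves; the α-alkoxide and one equivalent of aryllithium prevent over-addition) give α-hydroxy ketone 14, whose chelation-controlled (Cram-chelate) borohydride reduction, as in benzoin → meso-hydrobenzoin, sets C1 as R, anti to the C2 stereocenter carried from 9.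

Step 8
Reactants: 15 (1R,2S)-1-[3,4-bis(benzyloxy)phenyl]-3-[4-(benzyloxy)-2-hydroxyphenyl]propane-1,2-diol
Product: 16 (2R,3S)-7-(benzyloxy)-2-[3,4-bis(benzyloxy)phenyl]-3,4-dihydro-2H-chromen-3-ol
Conditions: p-TsOH·H2O (10 mol%), MeCN, 0 °C to rt
Reagents that add atoms: none
Why: acid-catalysed SN1 cycloetherification through the p-alkoxybenzylic cation, in which the phenol closes ring C mainly to the 2,3-trans isomer (about 3:1 expected; the minor cis isomer is 17 and is pooled with step 9), so C2 becomes R while C3 is untouched.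

Step 9
Reactants: 15 (1R,2S)-1-[3,4-bis(benzyloxy)phenyl]-3-[4-(benzyloxy)-2-hydroxyphenyl]propane-1,2-diol
Product: 17 (2S,3S)-7-(benzyloxy)-2-[3,4-bis(benzyloxy)phenyl]-3,4-dihydro-2H-chromen-3-ol
Conditions: PPh3, DIAD, THF, 0 °C to rt
Reagents that add atoms: none
Why: intramolecular Mitsunobu etherification, in which the phenoxide displaces the benzylic oxyphosphonium with inversion (1R becomes 2S) to give the 2,3-cis ring; any SN1 leakage only gives useful 16.

Step 10
Reactants: 16 (2R,3S)-7-(benzyloxy)-2-[3,4-bis(benzyloxy)phenyl]-3,4-dihydro-2H-chromen-3-ol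
Product: 18 (2R,3S,4S)-7-(benzyloxy)-2-[3,4-bis(benzyloxy)phenyl]-4-(2-ethoxyethoxy)-3,4-dihydro-2H-chromen-3-ol
Conditions: DDQ (1.5 equiv), 2-ethoxyethanol (10 equiv), CH2Cl2, rt
Reagents that add atoms: 2-ethoxyethanol CCOCCO
Why: DDQ benzylic oxidation, hydride abstraction from C4 (para to the 7-benzyloxy group) giving a quinone-methide cation that the alcohol traps anti to the 2-aryl group (3,4-cis); the C4 configuration is lost again in step 11.

Step 11
Reactants: 18 (2R,3S,4S)-7-(benzyloxy)-2-[3,4-bis(benzyloxy)phenyl]-4-(2-ethoxyethoxy)-3,4-dihydro-2H-chromen-3-ol; 17 (2S,3S)-7-(benzyloxy)-2-[3,4-bis(benzyloxy)phenyl]-3,4-dihydro-2H-chromen-3-ol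
Product: 19 7,3′,4′,7″,3‴,4‴-hexa-O-benzyl derivative of the target
Conditions: 17 (2.5 equiv, excess recovered), Me3SiOTf (0.2 equiv), CH2Cl2, −78 to −40 °C
Reagents that add atoms: none
Why: Lewis-acid ionisation to the flavan-4-yl cation and Friedel–Crafts attack by C6 of 17 (para to O1, less hindered than C8) from the face anti to the C3 hydroxyl gives the 3,4-trans (4α) C4–C6 bond, with excess 17 suppressing self-condensation.

Step 12
Reactants: 19 7,3′,4′,7″,3‴,4‴-hexa-O-benzyl derivative of the target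
Product: 20 (2R,3S,4R)-2-(3,4-dihydroxyphenyl)-4-[(2S,3S)-2-(3,4-dihydroxyphenyl)-3,7-dihydroxy-3,4-dihydro-2H-chromen-6-yl]-3,4-dihydro-2H-chromene-3,7-diol
Conditions: H2 (1 atm), Pd(OH)2/C, THF/MeOH, rt
Reagents that add atoms: none
Why: neutral hydrogenolysis of the six benzyl ethers leaves the benzylic ring bonds and all five stereocenters untouched.

**Compound list**
1 | resorcinol | Oc1cccc(O)c1 | starting material
2 | 3-(benzyloxy)phenol | Oc1cccc(OCc2ccccc2)c1 | intermediate
3 | oxalyl chloride | O=C(Cl)C(=O)Cl | starting material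
4 | 3-(benzyloxy)phenyl chloro(oxo)acetate | O=C(Cl)C(=O)Oc1cccc(OCc2ccccc2)c1 | intermediate
5 | 6-(benzyloxy)-1-benzofuran-2,3-dione | O=C1Oc2cc(OCc3ccccc3)ccc2C1=O | intermediate
6 | (trimethylsilyl)diazomethane | C[Si](C)(C)C=[N+]=[N-] | starting material
7 | 7-(benzyloxy)-3-[(trimethylsilyl)oxy]-2H-chromen-2-one | C[Si](C)(C)OC1=Cc2ccc(OCc3ccccc3)cc2OC1=O | intermediate
8 | 7-(benzyloxy)-3-hydroxy-2H-chromen-2-one | OC1=Cc2ccc(OCc3ccccc3)cc2OC1=O | intermediate
9 | (3S)-7-(benzyloxy)-3-hydroxy-3,4-dihydro-2H-chromen-2-one | O=C1Oc2cc(OCc3ccccc3)ccc2C[C@@H]1O | intermediate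
10 | catechol | Oc1ccccc1O | starting material
11 | 1,2-bis(benzyloxy)benzene | c1ccc(COc2ccccc2OCc2ccccc2)cc1 | intermediate
12 | 4-bromo-1,2-bis(benzyloxy)benzene | Brc1ccc(OCc2ccccc2)c(OCc2ccccc2)c1 | intermediate
13 | [3,4-bis(benzyloxy)phenyl]lithium | [Li]c1ccc(OCc2ccccc2)c(OCc2ccccc2)c1 | intermediate
14 | (2S)-1-[3,4-bis(benzyloxy)phenyl]-3-[4-(benzyloxy)-2-hydroxyphenyl]-2-hydroxypropan-1-one | O=C([C@@H](O)Cc1ccc(OCc2ccccc2)cc1O)c1ccc(OCc2ccccc2)c(OCc2ccccc2)c1 | intermediate
15 | (1R,2S)-1-[3,4-bis(benzyloxy)phenyl]-3-[4-(benzyloxy)-2-hydroxyphenyl]propane-1,2-diol (anti) | O[C@@H]([C@@H](O)Cc1ccc(OCc2ccccc2)cc1O)c1ccc(OCc2ccccc2)c(OCc2ccccc2)c1 | intermediate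
16 | (2R,3S)-7-(benzyloxy)-2-[3,4-bis(benzyloxy)phenyl]-3,4-dihydro-2H-chromen-3-ol (2,3-trans) | c1ccc(COc2ccc3c(c2)O[C@H](c2ccc(OCc4ccccc4)c(OCc4ccccc4)c2)[C@@H](O)C3)cc1 | intermediate
17 | (2S,3S)-7-(benzyloxy)-2-[3,4-bis(benzyloxy)phenyl]-3,4-dihydro-2H-chromen-3-ol (2,3-cis) | c1ccc(COc2ccc3c(c2)O[C@@H](c2ccc(OCc4ccccc4)c(OCc4ccccc4)c2)[C@@H](O)C3)cc1 | intermediate
18 | (2R,3S,4S)-7-(benzyloxy)-2-[3,4-bis(benzyloxy)phenyl]-4-(2-ethoxyethoxy)-3,4-dihydro-2H-chromen-3-ol (3,4-cis) | c1ccc(COc2ccc3c(c2)O[C@H](c2ccc(OCc4ccccc4)c(OCc4ccccc4)c2)[C@@H](O)[C@H]3OCCOCC)cc1 | intermediate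
19 | 7,3′,4′,7″,3‴,4‴-hexa-O-benzyl derivative of the target (all six phenols of 20 as benzyl ethers, both 3-OH free, same configuration as 20) | c1ccc(COc2ccc3c(c2)O[C@H](c2ccc(OCc4ccccc4)c(OCc4ccccc4)c2)[C@@H](O)[C@@H]3c2cc3c(cc2OCc2ccccc2)O[C@@H](c2ccc(OCc4ccccc4)c(OCc4ccccc4)c2)[C@@H](O)C3)cc1 | intermediate
20 | CNP0187520.2 | Oc1ccc2c(c1)O[C@H](c1ccc(O)c(O)c1)[C@@H](O)[C@@H]2c1cc2c(cc1O)O[C@@H](c1ccc(O)c(O)c1)[C@@H](O)C2 | target

**Step count and risks**

Total steps: 12. Longest linear sequence: 9 (steps 1, 2, 3, 4, 7, 8, 10, 11, 12).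

Risk 1, step 3 (ring expansion). Acyl instead of aryl migration, epoxide formation or O-alkylation could erode the yield. The fallback sets out from 2 and returns at 8 by condensation chemistry, bypassing dione 5. Magnesium-mediated ortho-formylation (MgCl2, Et3N, paraformaldehyde, MeCN, reflux) gives 4-(benzyloxy)-2-hydroxybenzaldehyde F1. Erlenmeyer condensation with N-acetylglycine (Ac2O, NaOAc, 110 °C) gives 3-acetamido-7-(benzyloxy)-2H-chromen-2-one F2. Acid hydrolysis (3 M HCl, EtOH, reflux) then gives 8.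

Risk 2, step 4 (the proposed new method). The keto tautomer may be too scarce for a useful rate, or the enantioselectivity may be low. The fallback uses known biocatalysis; it sets out from 8 and returns at 9. Ring opening with NaOH and adjustment to pH 7.5 gives sodium 3-[4-(benzyloxy)-2-hydroxyphenyl]-2-oxopropanoate F3. An L-specific 2-hydroxy acid dehydrogenase (L-lactate or L-2-hydroxyisocaproate dehydrogenase, NADH recycled by formate dehydrogenase and ammonium formate, 30 °C) reduces this arylpyruvate to sodium (2S)-3-[4-(benzyloxy)-2-hydroxyphenyl]-2-hydroxypropanoate F4. Acidification with HCl and gentle warming in toluene relactonises it to 9.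

Risk 3, step 10. With only one alkoxy group on ring A, DDQ may abstract the C2 hydrogen (benzylic to ring B) instead of the C4 hydrogen. The fallback sets out from 16 and returns at 19. Ligand-transfer acetoxylation with Pb(OAc)4 in benzene at rt gives 4β-acetoxy-7,3′,4′-tri-O-benzylfisetinidol F5 (acetate cis to the 3-OH). F5 replaces 18 in the union with 17 (BF3·OEt2, CH2Cl2, −40 °C) to give 19.

**Further compounds**
F1 | step 3 | 4-(benzyloxy)-2-hydroxybenzaldehyde | O=Cc1ccc(OCc2ccccc2)cc1O
F2 | step 3 | 3-acetamido-7-(benzyloxy)-2H-chromen-2-one | CC(=O)NC1=Cc2ccc(OCc3ccccc3)cc2OC1=O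
F3 | step 4 | sodium 3-[4-(benzyloxy)-2-hydroxyphenyl]-2-oxopropanoate | [Na+].[O-]C(=O)C(=O)Cc1ccc(OCc2ccccc2)cc1O
F4 | step 4 | sodium (2S)-3-[4-(benzyloxy)-2-hydroxyphenyl]-2-hydroxypropanoate | [Na+].[O-]C(=O)[C@@H](O)Cc1ccc(OCc2ccccc2)cc1O
F5 | step 10 | 4β-acetoxy-7,3′,4′-tri-O-benzylfisetinidol (16 with an acetoxy group at C4, cis to the 3-OH) | c1ccc(COc2ccc3c(c2)O[C@H](c2ccc(OCc4ccccc4)c(OCc4ccccc4)c2)[C@@H](O)[C@H]3OC(C)=O)cc1
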